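The butenolide is disconnected at its C3'=C4' olefin. The lactone ring (O1'–C2'(=O)–C3'H=C4'(CH3)–C5') with its exocyclic C5'=C15 enol-ether bond is read as an enolised α-diketone, CH3–C4'(=O)–C5'(OH)=C15H, in conjugation with the side-chain alkene. In one operation (triphenylphosphoranylidene)ketene acylates that enolic hydroxyl, delivering C2'–C3' as a phosphorus ylide, and the ylide closes the ring by Wittig olefination of the C4' methyl ketone. The complete (Z)-γ-ylidene butenolide thus appears at the last skeleton-building step. The precursor is an acyclic 3-hydroxy-3,5-dien-2-one on a decalin made from (+)-larixol, whose 6α-hydroxyl directs oxidation of the 4α-methyl (C18) by nitrite photolysis.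

Key step: step 13

Assumptions (remarks on the chemistry):
- The target γ-hydroxy aldehyde and its 18,6α-lactol are ring–chain tautomers; the last step liberates this equilibrating system, written as the open form.
- Labdane numbering is used for the decalin and the chain up to C15 (C17 = methyl on C8, C18 = 4α carbon, C19 = 4β-methyl, C20 = methyl on C10); primed locants O1'–C5' denote the butenolide.
- The acetal carbon C18 of compounds 7–12 and 16–20 is a temporary stereocentre formed as a mixture of anomers. It is left unspecified in the SMILES and is erased in the last step.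
- (+)-Larixol (from larch oleoresin), (triphenylphosphoranylidene)ketene and the Ohira–Bestmann reagent are purchased.

Step 1
Reactants: 1 (+)-larixol
Product: 2 6α-hydroxy-14,15-dinorlabd-8(17)-en-13-one
Conditions: KMnO4, acetone/H2O, 0 °C → rt
Reagents that add atoms: none
Why: Permanganate oxidation (dihydroxylation of the vinyl group, then glycol cleavage) is the usual degradation of a tertiary vinyl carbinol side chain to the 14,15-dinor-13-ketone, the hindered exocyclic 8(17)-alkene and the 6α-OH should react far more slowly, and the only stereocentre affected, C13, is removed.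

Step 2
Reactants: 2 6α-hydroxy-14,15-dinorlabd-8(17)-en-13-one
Product: 3 13-oxo-14,15-dinorlabd-8(17)-en-6α-yl nitrite
Conditions: NOCl, pyridine, −20 °C, dark
Reagents that add atoms: nitrosyl chloride, O=NCl
Why: O-Nitrosation of the single hydroxyl (alkyl nitrite formation) is fast in pyridine at low temperature and should outrun addition of NOCl to the hindered 1,1-disubstituted alkene, and C6 keeps its configuration because only the O–H bond reacts.

Step 3
Reactants: 3 13-oxo-14,15-dinorlabd-8(17)-en-6α-yl nitrite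
Product: 5 (E)-oxime of 6α-hydroxy-13-oxo-14,15-dinorlabd-8(17)-en-18-al, via C18-nitroso alcohol 4 (not isolated)
Conditions: hν (365 nm), benzene, 15 °C, Ar; then i-PrOH, 80 °C
Reagents that add atoms: none
Why: Barton nitrite photolysis: the 6α-alkoxy radical from O–NO homolysis abstracts hydrogen by a 1,5-shift from the peri 4α-methyl C18 (estimated at about 2.5 Å from O6 in an idealised chair–chair model, against about 3.5 Å for the 4β-methyl), NO recombines at C18 and the nitroso compound tautomerises to the oxime, which makes C4 a stereocentre with the functionalised carbon α and the remaining methyl β.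

Step 4
Reactants: 5 (E)-oxime of 6α-hydroxy-13-oxo-14,15-dinorlabd-8(17)-en-18-al
Product: 7 18,6α-lactol (6α,18-epoxy-18-hydroxy-14,15-dinorlabd-8(17)-en-13-one; both C18 anomers), via hydroxy aldehyde 6 (not isolated)
Conditions: TiCl3 (aq.), NH4OAc, THF/H2O, rt
Reagents that add atoms: water, O
Why: Reductive deoximation with buffered trivalent titanium (N–O cleavage to the imine, then hydrolysis) should free the aldehyde without touching the ketone or the alkene, and the peri 6α-OH then closes the five-membered lactol.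

Step 5
Reactants: 7 18,6α-lactol
Product: 8 6α,18-epoxy-18-methoxy-14,15-dinorlabd-8(17)-en-13-one (methyl acetal; both C18 anomers)
Conditions: MeOH, PPTS (cat.), rt
Reagents that add atoms: methanol, CO
Why: Acid-catalysed acetalisation of the lactol (Fischer glycosidation type) through the cyclic oxocarbenium ion masks the aldehyde and the 6α-OH in one base- and hydride-stable group, and the anomer mixture is inconsequential.

Step 6
Reactants: 8 6α,18-epoxy-18-methoxy-14,15-dinorlabd-8(17)-en-13-one
Product: 9 ethyl (13E)-6α,18-epoxy-18-methoxylabda-8(17),13-dien-15-oate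
Conditions: (EtO)2P(O)CH2CO2Et, NaH, THF, 0 → 50 °C
Reagents that add atoms: triethyl phosphonoacetate, CCOC(=O)CP(=O)(OCC)OCC
Why: Horner–Wadsworth–Emmons olefination of the methyl ketone should favour the 13E enoate, with the ester trans to the larger C12 chain, and the minor 13Z isomer would be removed by chromatography.

Step 7
Reactants: 9 ethyl (13E)-6α,18-epoxy-18-methoxylabda-8(17),13-dien-15-oate
Product: 10 ethyl (13E)-6α,18:8α,17-diepoxy-18-methoxylabd-13-en-15-oate
Conditions: mCPBA, NaHCO3, CH2Cl2, 0 °C
Reagents that add atoms: 3-chloroperoxybenzoic acid, OOC(=O)c1cccc(Cl)c1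
Why: Prilezhaev epoxidation is chemoselective for the electron-rich exocyclic alkene over the conjugated enoate, and the peracid should approach C8 from the α face (equatorial attack) because the axial C10 methyl blocks the β face, giving the 8α,17-epoxide.

Step 8
Reactants: 10 ethyl (13E)-6α,18:8α,17-diepoxy-18-methoxylabd-13-en-15-oate
Product: 11 (13E)-6α,18-epoxy-18-methoxylabd-13-ene-8α,15-diol
Conditions: LiAlH4, THF, 0 °C → rt
Reagents that add atoms: none
Why: Hydride reduction converts the enoate into the allylic alcohol (1,2-reduction) and opens the spiro-epoxide by SN2 attack at the primary C17, which leaves the C8–O bond set in step 7 untouched and so gives the 8α-hydroxy-8β-methyl carbinol, while the acetal is inert.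

Step 9
Reactants: 11 (13E)-6α,18-epoxy-18-methoxylabd-13-ene-8α,15-diol
Product: 12 (13E)-6α,18-epoxy-8α-hydroxy-18-methoxylabd-13-en-15-al
Conditions: MnO2, CH2Cl2, rt
Reagents that add atoms: none
Why: MnO2 oxidises only the primary allylic alcohol (allylic oxidation to the enal) and leaves the tertiary 8α-OH and the 13E geometry untouched.

Step 10
Reactants: 13 dimethyl (1-diazo-2-oxopropyl)phosphonate (Ohira–Bestmann reagent)
Product: 14 dimethyl (1-hydroxy-2-oxopropyl)phosphonate (racemic)
Conditions: Rh2(OAc)4 (1 mol %), H2O, ClCH2CH2Cl, 60 °C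
Reagents that add atoms: water, O
Why: Rhodium-carbenoid O–H insertion of the diazo phosphonate into water gives the α-hydroxy β-keto phosphonate under neutral conditions.

Step 11
Reactants: 14 dimethyl (1-hydroxy-2-oxopropyl)phosphonate
Product: 15 dimethyl [1-(tert-butyldimethylsilyloxy)-2-oxopropyl]phosphonate (racemic)
Conditions: TBSOTf, 2,6-lutidine, CH2Cl2, −78 → 0 °C
Reagents that add atoms: tert-butyldimethylsilyl triflate, CC(C)(C)[Si](C)(C)OS(=O)(=O)C(F)(F)F
Why: O-Silylation with the silyl triflate and a hindered weak base is fast at low temperature and avoids the base-induced phosphonate–phosphate (phospha-Brook) rearrangement of the α-hydroxy phosphonate.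

Step 12
Reactants: 12 (13E)-6α,18-epoxy-8α-hydroxy-18-methoxylabd-13-en-15-al; 15 dimethyl [1-(tert-butyldimethylsilyloxy)-2-oxopropyl]phosphonate
Product: 17 (3Z,5E)-3-hydroxy-6-methyl-8-(decalin-C9-yl)octa-3,5-dien-2-one (enol form of the α-diketone; decalin as in 12), via silyl enol ether 16 (not isolated)
Conditions: LiCl, DBU, MeCN, 0 °C → rt; then AcOH, TBAF, THF, 0 °C
Reagents that add atoms: none
Why: Masamune–Roush Horner–Wadsworth–Emmons olefination of the β-keto phosphonate with enal 12 forms the C15=C5' bond, normally with the acetyl group trans to the chain (3Z), and fluoride desilylation in the same flask releases the hydrogen-bonded enol of the α-diketone, which can also correct any 3E isomer through its diketone tautomer.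

Step 13
Reactants: 17 (3Z,5E)-3-hydroxy-dienone (enolised α-diketone)
Product: 19 18-O-methyl lactol acetal of the target (Z)-ylidene butenolide, via ester ylide 18 (not isolated)
Conditions: Ph3P=C=C=O (1.1 equiv), toluene, rt then 90 °C, Ar, dark
Reagents that add atoms: (triphenylphosphoranylidene)ketene, O=C=C=P(c1ccccc1)(c1ccccc1)c1ccccc1
Why: The acidic enolic OH of 17 protonates the ylide carbon of Ph3P=C=C=O and the enolate adds to the resulting ketenylphosphonium ion to give ester ylide 18, whose ylide carbon C3' attacks the adjacent C4' methyl ketone; collapse of the oxaphosphetane expels Ph3P=O and forms the C3'=C4' double bond (intramolecular Wittig olefination). The closest known reactions are the tandem addition/Wittig lactonisation of this ylide with α-hydroxy ketones to butenolides and with ortho-hydroxyaryl ketones to coumarins; the enol of an α-diketone combines the α-relationship of the first with the acidic sp2-bound hydroxyl of the second. The only ring closed is the five-membered lactone, by 5-exo-trig attack of C3' on the C4' carbonyl, which is the only carbonyl within reach because the ester oxygen and the acetyl group sit on the same carbon C5'. No stereocentre is formed; the exocyclic C5'=C15 geometry is carried over from the hydrogen-bonded (Z)-enol and is also the thermodynamic one, since the E isomer would press C14 against the C4' methyl. The step needs O-acylation of the enol in preference to the tertiary 8α-OH, secured by the far higher acidity of the enol and the mild addition phase, and it needs the ester ylide to find no aldehyde, secured by the C18 methyl acetal.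

Step 14
Reactants: 19 18-O-methyl lactol acetal of the target
Product: 21 target CNP0278517.1 (6α,8α-dihydroxy-18-al with the (Z)-ylidene butenolide side chain), via lactol tautomer 20 (not isolated)
Conditions: AcOH/THF/H2O (3:1:1), 35 °C, dark
Reagents that add atoms: water, O
Why: Mild aqueous acetic acid hydrolyses the cyclic methyl acetal through the oxocarbenium ion (acetal hydrolysis) to the lactol, the ring–chain tautomer of the target hydroxy aldehyde, under conditions that the ylidene butenolide, the triene and the tertiary carbinol should tolerate.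

Compound list
1 | (+)-larixol, labda-8(17),14-diene-6α,13(S)-diol | C=C[C@@](C)(O)CC[C@@H]1[C@@]2(C)CCCC(C)(C)[C@@H]2[C@@H](O)CC1=C | starting material
2 | 6α-hydroxy-14,15-dinorlabd-8(17)-en-13-one | CC(=O)CC[C@@H]1[C@@]2(C)CCCC(C)(C)[C@@H]2[C@@H](O)CC1=C | intermediate
3 | 13-oxo-14,15-dinorlabd-8(17)-en-6α-yl nitrite | CC(=O)CC[C@@H]1[C@@]2(C)CCCC(C)(C)[C@@H]2[C@@H](ON=O)CC1=C | intermediate
4 | 6α-hydroxy-18-nitroso-14,15-dinorlabd-8(17)-en-13-one (not isolated) | CC(=O)CC[C@@H]1[C@@]2(C)CCC[C@@](C)(CN=O)[C@@H]2[C@@H](O)CC1=C | intermediate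
5 | (E)-oxime of 6α-hydroxy-13-oxo-14,15-dinorlabd-8(17)-en-18-al | CC(=O)CC[C@@H]1[C@@]2(C)CCC[C@@](C)(/C=N/O)[C@@H]2[C@@H](O)CC1=C | intermediate
6 | 6α-hydroxy-13-oxo-14,15-dinorlabd-8(17)-en-18-al (not isolated) | CC(=O)CC[C@@H]1[C@@]2(C)CCC[C@@](C)(C=O)[C@@H]2[C@@H](O)CC1=C | intermediate
7 | 6α,18-epoxy-18-hydroxy-14,15-dinorlabd-8(17)-en-13-one (lactol, C18 anomers) | CC(=O)CC[C@@H]1[C@@]2(C)CCC[C@@](C)(C(O)O3)[C@@H]2[C@@H]3CC1=C | intermediate
8 | 6α,18-epoxy-18-methoxy-14,15-dinorlabd-8(17)-en-13-one (C18 anomers) | CC(=O)CC[C@@H]1[C@@]2(C)CCC[C@@](C)(C(OC)O3)[C@@H]2[C@@H]3CC1=C | intermediate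
9 | ethyl (13E)-6α,18-epoxy-18-methoxylabda-8(17),13-dien-15-oate | CCOC(=O)/C=C(\C)CC[C@@H]1[C@@]2(C)CCC[C@@](C)(C(OC)O3)[C@@H]2[C@@H]3CC1=C | intermediate
10 | ethyl (13E)-6α,18:8α,17-diepoxy-18-methoxylabd-13-en-15-oate | CCOC(=O)/C=C(\C)CC[C@@H]1[C@@]2(C)CCC[C@@](C)(C(OC)O3)[C@@H]2[C@@H]3C[C@]14CO4 | intermediate
11 | (13E)-6α,18-epoxy-18-methoxylabd-13-ene-8α,15-diol | OC/C=C(\C)CC[C@@H]1[C@@]2(C)CCC[C@@](C)(C(OC)O3)[C@@H]2[C@@H]3C[C@@]1(C)O | intermediate
12 | (13E)-6α,18-epoxy-8α-hydroxy-18-methoxylabd-13-en-15-al | O=C/C=C(\C)CC[C@@H]1[C@@]2(C)CCC[C@@](C)(C(OC)O3)[C@@H]2[C@@H]3C[C@@]1(C)O | intermediate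
13 | dimethyl (1-diazo-2-oxopropyl)phosphonate | CC(=O)C(=[N+]=[N-])P(=O)(OC)OC | starting material
14 | dimethyl (1-hydroxy-2-oxopropyl)phosphonate (racemic) | CC(=O)C(O)P(=O)(OC)OC | intermediate
15 | dimethyl [1-(tert-butyldimethylsilyloxy)-2-oxopropyl]phosphonate (racemic) | CC(=O)C(O[Si](C)(C)C(C)(C)C)P(=O)(OC)OC | intermediate
16 | (3Z,5E)-3-(tert-butyldimethylsilyloxy)-6-methyl-8-(decalin-C9-yl)octa-3,5-dien-2-one (not isolated) | CC(C)(C)[Si](C)(C)O/C(C(C)=O)=C\C=C(/C)CC[C@@H]1[C@@]2(C)CCC[C@@](C)(C(OC)O3)[C@@H]2[C@@H]3C[C@@]1(C)O | intermediate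
17 | (3Z,5E)-3-hydroxy-6-methyl-8-(decalin-C9-yl)octa-3,5-dien-2-one (enolised α-diketone) | O/C(C(C)=O)=C\C=C(/C)CC[C@@H]1[C@@]2(C)CCC[C@@](C)(C(OC)O3)[C@@H]2[C@@H]3C[C@@]1(C)O | intermediate
18 | enol (triphenylphosphoranylidene)acetate of 17 (ester ylide, not isolated) | O=C(C=P(c1ccccc1)(c1ccccc1)c1ccccc1)O/C(C(C)=O)=C\C=C(/C)CC[C@@H]1[C@@]2(C)CCC[C@@](C)(C(OC)O3)[C@@H]2[C@@H]3C[C@@]1(C)O | intermediate
19 | 18-O-methyl lactol acetal of the target (Z-ylidene butenolide, 13E) | CC1=CC(=O)O/C1=C\C=C(/C)CC[C@@H]1[C@@]2(C)CCC[C@@](C)(C(OC)O3)[C@@H]2[C@@H]3C[C@@]1(C)O | intermediate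
20 | 18,6α-lactol tautomer of the target (not isolated) | CC1=CC(=O)O/C1=C\C=C(/C)CC[C@@H]1[C@@]2(C)CCC[C@@](C)(C(O)O3)[C@@H]2[C@@H]3C[C@@]1(C)O | intermediate
21 | CNP0278517.1 | CC1=CC(=O)O/C1=C\C=C(/C)CC[C@@H]1[C@@]2(C)CCC[C@@](C)(C=O)[C@@H]2[C@@H](O)C[C@@]1(C)O | target

Total step count: 14. Longest linear sequence: 12 steps (steps 1–9 and 12–14); steps 10–11 prepare the phosphonate.

Steps most likely to fail

1. Step 13 (key step). The ester-stabilised phosphorane may add too slowly to the cross-conjugated ketone that is flanked by the enol ester. Loss of ketene from the enol ester and acyl transfer would then compete with ring closure. The fallback sets out from 17 and comes back at 19. The enolic OH of 17 is esterified with diethylphosphonoacetic acid (DCC, DMAP cat., CH2Cl2, 0 °C) to give the enol phosphonoacetate F1. The same C3'=C4' bond is then closed by an intramolecular Horner–Wadsworth–Emmons reaction of the more nucleophilic phosphonate carbanion (LiCl, i-Pr2NEt, MeCN, rt), the established route from acyloxy ketones to butenolides, which gives 19.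

2. Step 12. The hindered, doubly stabilised α-silyloxy phosphonate anion may add too slowly to the conjugated aldehyde, so that silyl migration or phosphonate–phosphate rearrangement of the reagent takes over. The fallback sets out from 12 and comes back at 16, which is then desilylated as in the second stage of step 12. Commercial 1-(tert-butyldimethylsilyloxy)propan-2-one is converted under equilibrating conditions (TMSCl, NaI, Et3N, MeCN) into (Z)-1-(tert-butyldimethylsilyloxy)-2-(trimethylsilyloxy)prop-1-ene F2. A Lewis-base-catalysed Mukaiyama aldol addition of F2 to enal 12 (LiOAc cat., DMF, −20 °C) gives the O-trimethylsilyl aldol F3. Mild acidic work-up (citric acid, MeOH) desilylates it to the β-hydroxy-α-silyloxy ketone F4, a diastereomer mixture whose two new stereocentres are removed next. Acetylation (Ac2O, DMAP, pyridine) gives the acetate F5, and DBU (toluene, 50 °C) eliminates acetic acid by an E1cB pathway to give 16.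

3. Step 3. The 1,5-hydrogen transfer may lose to β-fragmentation of the C6 alkoxy radical, and the radical pair may be intercepted by the exocyclic alkene or the ketone may react photochemically. The fallback sets out from 2 and comes back at 11, replacing steps 2–8 by a hypoiodite relay with the alkene masked. Compound 2 is epoxidised (mCPBA, NaHCO3, CH2Cl2, 0 °C) to 8α,17-epoxy-6α-hydroxy-14,15-dinorlabdan-13-one F6. A Suárez hypoiodite reaction (PhI(OAc)2, I2, cyclohexane, visible light) closes the 6α,18-cyclic ether and gives 6α,18:8α,17-diepoxy-14,15-dinorlabdan-13-one F7. LiAlH4 (THF) opens the epoxide and reduces the ketone to give 6α,18-epoxy-14,15-dinorlabdane-8α,13-diol F8. RuCl3 (cat.)/NaIO4 (CCl4/MeCN/H2O) reoxidises C13 and oxidises the ether CH2, giving 8α-hydroxy-13-oxo-14,15-dinorlabdan-18,6α-olide F9. Horner–Wadsworth–Emmons olefination as in step 6 gives ethyl (13E)-8α-hydroxy-18-oxo-6α,18-epoxylabd-13-en-15-oate F10. DIBAL-H (CH2Cl2, −78 °C) reduces the ester to the allylic alcohol and the lactone to the lactol, giving (13E)-6α,18-epoxylabd-13-ene-8α,15,18-triol F11. MeOH/PPTS converts the lactol into the methyl acetal 11.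

Further compounds
F1 | step 13 | enol (diethoxyphosphoryl)acetate of 17 | CCOP(=O)(OCC)CC(=O)O/C(C(C)=O)=C\C=C(/C)CC[C@@H]1[C@@]2(C)CCC[C@@](C)(C(OC)O3)[C@@H]2[C@@H]3C[C@@]1(C)O
F2 | step 12 | (Z)-1-(tert-butyldimethylsilyloxy)-2-(trimethylsilyloxy)prop-1-ene | C/C(O[Si](C)(C)C)=C/O[Si](C)(C)C(C)(C)C
F3 | step 12 | O-trimethylsilyl aldol of 12 (α-silyloxy ketone, diastereomer mixture) | CC(=O)C(O[Si](C)(C)C(C)(C)C)C(O[Si](C)(C)C)/C=C(\C)CC[C@@H]1[C@@]2(C)CCC[C@@](C)(C(OC)O3)[C@@H]2[C@@H]3C[C@@]1(C)O
F4 | step 12 | β-hydroxy-α-(tert-butyldimethylsilyloxy) ketone (diastereomer mixture) | CC(=O)C(O[Si](C)(C)C(C)(C)C)C(O)/C=C(\C)CC[C@@H]1[C@@]2(C)CCC[C@@](C)(C(OC)O3)[C@@H]2[C@@H]3C[C@@]1(C)O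
F5 | step 12 | β-acetoxy-α-(tert-butyldimethylsilyloxy) ketone (diastereomer mixture) | CC(=O)C(O[Si](C)(C)C(C)(C)C)C(OC(C)=O)/C=C(\C)CC[C@@H]1[C@@]2(C)CCC[C@@](C)(C(OC)O3)[C@@H]2[C@@H]3C[C@@]1(C)O
F6 | step 3 | 8α,17-epoxy-6α-hydroxy-14,15-dinorlabdan-13-one | CC(=O)CC[C@@H]1[C@@]2(C)CCCC(C)(C)[C@@H]2[C@@H](O)C[C@]13CO3
F7 | step 3 | 6α,18:8α,17-diepoxy-14,15-dinorlabdan-13-one | CC(=O)CC[C@@H]1[C@@]2(C)CCC[C@@](C)(CO4)[C@@H]2[C@@H]4C[C@]13CO3
F8 | step 3 | 6α,18-epoxy-14,15-dinorlabdane-8α,13-diol (C13 epimers) | CC(O)CC[C@@H]1[C@@]2(C)CCC[C@@](C)(CO4)[C@@H]2[C@@H]4C[C@@]1(C)O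
F9 | step 3 | 8α-hydroxy-13-oxo-14,15-dinorlabdan-18,6α-olide | CC(=O)CC[C@@H]1[C@@]2(C)CCC[C@@](C)(C(=O)O4)[C@@H]2[C@@H]4C[C@@]1(C)O
F10 | step 3 | ethyl (13E)-8α-hydroxy-18-oxo-6α,18-epoxylabd-13-en-15-oate | CCOC(=O)/C=C(\C)CC[C@@H]1[C@@]2(C)CCC[C@@](C)(C(=O)O4)[C@@H]2[C@@H]4C[C@@]1(C)O
F11 | step 3 | (13E)-6α,18-epoxylabd-13-ene-8α,15,18-triol (lactol, C18 anomers) | OC/C=C(\C)CC[C@@H]1[C@@]2(C)CCC[C@@](C)(C(O)O4)[C@@H]2[C@@H]4C[C@@]1(C)O
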